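Ring A is cut at C1–C2 and C4–C5 (labdane numbering): C2–C3–C4 with its ester carbon becomes methyl 2-methylacetoacetate, the rest an achiral (E,E)-diene allylic bromide. The key step is a one-flask anion–radical [3+3] annulation: the acetoacetate dianion is allylated at C2 by the C1 bromide, and oxidation of the resulting keto ester by trivalent manganese closes ring A at C4–C5, ring B at C9–C10 and releases the C8=C17 methylene. It exploits the C3 carbonyl flanked by C2 and C4 and the C5=C10 and C8=C9 alkenes of the isoprenoid chain. A ketoreductase then resolves the racemate while setting C3; decarboxylative alkenylation adds C13–C16.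

Key step: step 4

Remark: positions are given in labdane numbering (ester carbon = C19, 4β); the key step gives the racemate, and the absolute configuration is fixed by the enzymatic kinetic resolution in step 5, which can pass on at most half of the material.

Step 1
Reactants: 1 geranyl bromide; 2 tert-butyl acetate
Product: 4 tert-butyl (4E)-5,9-dimethyldeca-4,8-dienoate, via lithium enolate 3 (not isolated)
Conditions: 2, LiN(i-Pr)2, THF, −78 °C; then 1, DMPU, −78 to 0 °C
Reagents that add atoms: none
Why: Alkylation of the lithium ester enolate at the primary allylic bromide (SN2) installs the C11–C13 handle without touching the E alkene; no stereocentre is formed.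

Step 2
Reactants: 4 tert-butyl (4E)-5,9-dimethyldeca-4,8-dienoate
Product: 5 tert-butyl (4E,8E)-10-hydroxy-5,9-dimethyldeca-4,8-dienoate
Conditions: SeO2 (cat.), t-BuOOH, salicylic acid (cat.), CH2Cl2, 0 °C to rt
Reagents that add atoms: tert-butyl hydroperoxide, CC(C)(C)OO (oxygen relayed by catalytic SeO2, O=[Se]=O)
Why: SeO2 allylic oxidation (ene reaction, then [2,3]-sigmatropic shift) is selective for the E methyl of the terminal isopropylidene of polyprenyl chains and should give the E allylic alcohol whose carbinol carbon becomes C1.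

Step 3
Reactants: 5 tert-butyl (4E,8E)-10-hydroxy-5,9-dimethyldeca-4,8-dienoate
Product: 6 tert-butyl (4E,8E)-10-bromo-5,9-dimethyldeca-4,8-dienoate
Conditions: CBr4, PPh3, CH2Cl2, 0 °C
Reagents that add atoms: carbon tetrabromide, BrC(Br)(Br)Br
Why: The Appel reaction converts the primary allylic alcohol into the bromide under neutral conditions, without allylic transposition and with the tert-butyl ester intact.

Step 4
Reactants: 6 tert-butyl (4E,8E)-10-bromo-5,9-dimethyldeca-4,8-dienoate; 7 methyl 2-methyl-3-oxobutanoate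
Product: 10 rac-13-tert-butyl 19-methyl 3-oxo-14,15,16-trinorlabd-8(17)-ene-13,19-dioate, via dianion 8 (not isolated), via keto ester 9 (not isolated)
Conditions: 7, NaH, THF, 0 °C; n-BuLi, 0 °C; 6, 0 °C; then AcOH, THF distilled off from the same flask; Mn(OAc)3·2H2O (2.2 equiv), Cu(OAc)2·H2O (1 equiv), degassed AcOH, 25–40 °C
Reagents that add atoms: none
Why: The sodium lithium dianion 8 attacks the primary allylic bromide 6 through its terminal C2 carbon (SN2, γ-alkylation of an acetoacetate dianion), and after acidification Mn(OAc)3 oxidises the 2-methyl-3-oxo ester 9 to the C4 radical. The closest known reaction type is the Mn(OAc)3/Cu(OAc)2 oxidative free-radical polycyclisation of unsaturated 2-alkyl-3-oxo esters, here telescoped with the dianion alkylation. Ring A closes 6-endo-trig (C4 onto C5 of the C5=C10 alkene), ring B closes 6-endo-trig (the tertiary C10 radical onto C9 of the C8=C9 alkene), and the tertiary C8 radical is oxidised by divalent copper, whose alkylcopper intermediate loses a C17 hydrogen to give the exocyclic alkene. C5, C10 and C9 follow from the chair–chair transition state of the (E,E)-diene (trans ring fusion, C9 chain equatorial), and C4 from the planar radical placing the smaller CO2Me axial (syn to the C10 methyl) and its methyl equatorial, as in known cyclisations of this ester class. The step needs C2 over C4 alkylation, secured by the higher reactivity of the terminal carbanion, and exocyclic over endocyclic alkene formation, secured by the copper-mediated elimination; the side chain is cut back to a saturated ester so that no third alkene can continue the cascade.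

Step 5
Reactants: 10 rac-13-tert-butyl 19-methyl 3-oxo-14,15,16-trinorlabd-8(17)-ene-13,19-dioate
Product: 11 13-tert-butyl 19-methyl (3R,4R,5R,9S,10R)-3-hydroxy-14,15,16-trinorlabd-8(17)-ene-13,19-dioate
Conditions: ketoreductase (NADPH-dependent, chosen from a screening panel), NADP+ (cat.), i-PrOH, phosphate buffer pH 7, DMSO, 30 °C, stopped near half conversion
Reagents that add atoms: none
Why: Enzymatic kinetic resolution by carbonyl reduction, a known behaviour of ketoreductases towards racemic cyclic 2,2-disubstituted 3-oxo esters: the active site should accept only the (4R,5R,9S,10R) enantiomer and deliver hydride to the C3 face that gives the axial 3R (3α) alcohol, while the other enantiomer stays as ketone and is removed by chromatography.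

Step 6
Reactants: 11 13-tert-butyl 19-methyl (3R,4R,5R,9S,10R)-3-hydroxy-14,15,16-trinorlabd-8(17)-ene-13,19-dioate
Product: 12 13-tert-butyl 19-methyl (3R,4R,5R,9S,10R)-3-acetoxy-14,15,16-trinorlabd-8(17)-ene-13,19-dioate
Conditions: Ac2O, DMAP, pyridine, 40 °C
Reagents that add atoms: acetic anhydride, CC(=O)OC(C)=O
Why: DMAP-catalysed acetylation of the hindered axial secondary alcohol; both esters and the alkene are inert and no stereocentre is touched.

Step 7
Reactants: 12 13-tert-butyl 19-methyl (3R,4R,5R,9S,10R)-3-acetoxy-14,15,16-trinorlabd-8(17)-ene-13,19-dioate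
Product: 14 (3R,4R,5R,9S,10R)-3-acetoxy-19-methoxy-19-oxo-14,15,16-trinorlabd-8(17)-en-13-oic acid, via trimethylsilyl ester 13 (not isolated)
Conditions: TMSOTf, 2,6-lutidine, CH2Cl2, 0 °C; then H2O
Reagents that add atoms: none
Why: Silyl triflate-mediated tert-butyl ester cleavage (O-silylation, loss of isobutene) is non-protic, so the 8(17)-alkene, the acetate and the hindered methyl ester should survive, and silyl ester 13 is hydrolysed on work-up.

Step 8
Reactants: 15 but-2-yn-1-ol
Product: 16 tert-butyl(but-2-yn-1-yloxy)dimethylsilane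
Conditions: TBSCl, imidazole, CH2Cl2, rt
Reagents that add atoms: tert-butyldimethylsilyl chloride, CC(C)(C)[Si](C)(C)Cl
Why: Standard silylation of the primary propargylic alcohol.

Step 9
Reactants: 16 tert-butyl(but-2-yn-1-yloxy)dimethylsilane
Product: 18 tert-butyl{[(2E)-3-iodobut-2-en-1-yl]oxy}dimethylsilane, via alkenylzirconocene 17 (not isolated)
Conditions: Cp2Zr(H)Cl (excess), THF, 50 °C; then I2, 0 °C
Reagents that add atoms: iodine, II
Why: syn-Hydrozirconation of the 2-alkyne, equilibrated by excess Cp2Zr(H)Cl to the regioisomer with zirconium on the methyl-bearing carbon, then iodinolysis with retention, fixes the E geometry of the future C13=C14 bond.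

Step 10
Reactants: 14 (3R,4R,5R,9S,10R)-3-acetoxy-19-methoxy-19-oxo-14,15,16-trinorlabd-8(17)-en-13-oic acid; 18 tert-butyl{[(2E)-3-iodobut-2-en-1-yl]oxy}dimethylsilane
Product: 22 methyl (3R,4R,5R,9S,10R,13E)-3-acetoxy-15-[(tert-butyldimethylsilyl)oxy]labda-8(17),13-dien-19-oate, via alkenyllithium 19 (not isolated), via alkenylzinc chloride 20 (not isolated), via phthalimidyl ester 21 (not isolated)
Conditions: 18, t-BuLi (2 equiv), Et2O, −78 °C, then ZnCl2, THF, to rt; 14, N-hydroxyphthalimide, DIC, DMAP (cat.), CH2Cl2, rt; then Ni(acac)2 (cat.), 2,2'-bipyridine (cat.), THF/DMF, rt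
Reagents that add atoms: none
Why: Nickel-catalysed decarboxylative alkenylation of a redox-active ester: single-electron reduction of 21 expels CO2 and phthalimide to give the primary C12 radical, which nickel couples with alkenylzinc 20 with retention of its E geometry; the acetate, methyl ester and 8(17)-alkene are spectators.

Step 11
Reactants: 22 methyl (3R,4R,5R,9S,10R,13E)-3-acetoxy-15-[(tert-butyldimethylsilyl)oxy]labda-8(17),13-dien-19-oate
Product: 23 methyl (3R,4R,5R,9S,10R,13E)-3-acetoxy-15-hydroxylabda-8(17),13-dien-19-oate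
Conditions: HF·pyridine, pyridine, THF, 0 °C
Reagents that add atoms: none
Why: Buffered fluoride desilylation of the primary allylic silyl ether should leave the acetate, the methyl ester and both alkenes untouched and give the target.

Compound list
1 | geranyl bromide, (2E)-1-bromo-3,7-dimethylocta-2,6-diene | CC(C)=CCC/C(C)=C/CBr | starting material
2 | tert-butyl acetate | CC(=O)OC(C)(C)C | starting material
3 | lithium enolate of tert-butyl acetate (not isolated) | [Li+].C=C([O-])OC(C)(C)C | intermediate
4 | tert-butyl (4E)-5,9-dimethyldeca-4,8-dienoate | CC(C)=CCC/C(C)=C/CCC(=O)OC(C)(C)C | intermediate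
5 | tert-butyl (4E,8E)-10-hydroxy-5,9-dimethyldeca-4,8-dienoate | OC/C(C)=C/CC/C(C)=C/CCC(=O)OC(C)(C)C | intermediate
6 | tert-butyl (4E,8E)-10-bromo-5,9-dimethyldeca-4,8-dienoate | BrC/C(C)=C/CC/C(C)=C/CCC(=O)OC(C)(C)C | intermediate
7 | methyl 2-methyl-3-oxobutanoate (methyl 2-methylacetoacetate) | COC(=O)C(C)C(C)=O | starting material
8 | sodium lithium dianion of methyl 2-methyl-3-oxobutanoate (not isolated) | [Na+].[Li+].[CH2-]C([O-])=C(C)C(=O)OC | intermediate
9 | 14-tert-butyl 1-methyl (6E,10E)-2,6,10-trimethyl-3-oxotetradeca-6,10-dienedioate, C2 unassigned (not isolated) | COC(=O)C(C)C(=O)CC/C(C)=C/CC/C(C)=C/CCC(=O)OC(C)(C)C | intermediate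
10 | rac-13-tert-butyl 19-methyl 3-oxo-14,15,16-trinorlabd-8(17)-ene-13,19-dioate: trans-decalin, 4β-CO2Me (axial), 4α-Me, 5α-H, 9α-H, 10β-Me, C9 bearing CH2CH2CO2t-Bu; racemate, SMILES shows the (4R,5R,9S,10R) enantiomer that is carried on | C=C1CC[C@@H]2[C@](C)(CCC(=O)[C@]2(C)C(=O)OC)[C@H]1CCC(=O)OC(C)(C)C | intermediate
11 | 13-tert-butyl 19-methyl (3R,4R,5R,9S,10R)-3-hydroxy-14,15,16-trinorlabd-8(17)-ene-13,19-dioate (3α-OH, axial) | C=C1CC[C@@H]2[C@](C)(CC[C@@H](O)[C@]2(C)C(=O)OC)[C@H]1CCC(=O)OC(C)(C)C | intermediate
12 | 13-tert-butyl 19-methyl (3R,4R,5R,9S,10R)-3-acetoxy-14,15,16-trinorlabd-8(17)-ene-13,19-dioate | C=C1CC[C@@H]2[C@](C)(CC[C@@H](OC(C)=O)[C@]2(C)C(=O)OC)[C@H]1CCC(=O)OC(C)(C)C | intermediate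
13 | 19-methyl 13-trimethylsilyl (3R,4R,5R,9S,10R)-3-acetoxy-14,15,16-trinorlabd-8(17)-ene-13,19-dioate (not isolated) | C=C1CC[C@@H]2[C@](C)(CC[C@@H](OC(C)=O)[C@]2(C)C(=O)OC)[C@H]1CCC(=O)O[Si](C)(C)C | intermediate
14 | (3R,4R,5R,9S,10R)-3-acetoxy-19-methoxy-19-oxo-14,15,16-trinorlabd-8(17)-en-13-oic acid | C=C1CC[C@@H]2[C@](C)(CC[C@@H](OC(C)=O)[C@]2(C)C(=O)OC)[C@H]1CCC(=O)O | intermediate
15 | but-2-yn-1-ol | CC#CCO | starting material
16 | tert-butyl(but-2-yn-1-yloxy)dimethylsilane | CC#CCO[Si](C)(C)C(C)(C)C | intermediate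
17 | (E)-alkenylzirconocene chloride, Cp2Zr(Cl) on C3 of the 1-silyloxybut-2-ene (not isolated) | C/C(=C\CO[Si](C)(C)C(C)(C)C)[Zr](Cl)(C1C=CC=C1)C1C=CC=C1 | intermediate
18 | tert-butyl{[(2E)-3-iodobut-2-en-1-yl]oxy}dimethylsilane | C/C(I)=C\CO[Si](C)(C)C(C)(C)C | intermediate
19 | (E)-alkenyllithium from 18, lithium in place of iodine (not isolated) | C/C([Li])=C\CO[Si](C)(C)C(C)(C)C | intermediate
20 | (E)-alkenylzinc chloride from 19 (not isolated) | C/C([Zn]Cl)=C\CO[Si](C)(C)C(C)(C)C | intermediate
21 | 1,3-dioxoisoindolin-2-yl (N-hydroxyphthalimide) ester of acid 14 (not isolated) | C=C1CC[C@@H]2[C@](C)(CC[C@@H](OC(C)=O)[C@]2(C)C(=O)OC)[C@H]1CCC(=O)ON1C(=O)c2ccccc2C1=O | intermediate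
22 | methyl (3R,4R,5R,9S,10R,13E)-3-acetoxy-15-[(tert-butyldimethylsilyl)oxy]labda-8(17),13-dien-19-oate | C=C1CC[C@@H]2[C@](C)(CC[C@@H](OC(C)=O)[C@]2(C)C(=O)OC)[C@H]1CC/C(C)=C/CO[Si](C)(C)C(C)(C)C | intermediate
23 | methyl (3R,4R,5R,9S,10R,13E)-3-acetoxy-15-hydroxylabda-8(17),13-dien-19-oate (3α-OAc, 4β-CO2Me) | C=C1CC[C@@H]2[C@](C)(CC[C@@H](OC(C)=O)[C@]2(C)C(=O)OC)[C@H]1CC/C(C)=C/CO | target

Total step count: 11. Longest linear sequence: 9 steps (steps 1–7, 10 and 11); steps 8 and 9 make the alkenyl partner.

Steps most likely to fail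

Step 4 (key step). The terminating oxidation can lose site control (hydrogen loss from C7 or C9 instead of C17, or capture of the C8 centre by acetate or the side-chain ester), the C10 radical can be oxidised before ring B closes, and salts or residual THF in the telescoped medium can slow formation of the manganese enolate.

Step 5. The ketone is flanked by the quaternary C4, so turnover may be slow, and discrimination between the two enantiomers may be insufficient. Fallback: 10 is reduced with LiBH(s-Bu)3 (THF, −78 °C), whose equatorial hydride delivery should give the racemic 3α-alcohol F1. Its enantiomers are separated by preparative chromatography on a chiral stationary phase, and the (3R) enantiomer is 11.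

Step 10. Reduction or dimerisation of the primary C12 radical and protonation of the alkenylzinc can outrun the cross-coupling. Fallback: acid 14 is converted (oxalyl chloride, then the sodium salt of N-hydroxypyridine-2-thione) into the thiohydroxamate ester F2. Photolysis of F2 with iodoform (Barton decarboxylation conditions) should give the C12 iodide F3. Zinc insertion (Zn, LiCl, THF) gives the alkylzinc iodide F4, and Negishi coupling with vinyl iodide 18 under Pd(PPh3)4 catalysis returns the route to 22.

Further compounds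
F1 | step 5 | racemic 13-tert-butyl 19-methyl 3α-hydroxy-14,15,16-trinorlabd-8(17)-ene-13,19-dioate (11 and its enantiomer) | C=C1CC[C@@H]2[C@](C)(CC[C@@H](O)[C@]2(C)C(=O)OC)[C@H]1CCC(=O)OC(C)(C)C.C=C1CC[C@H]2[C@@](C)(CC[C@H](O)[C@@]2(C)C(=O)OC)[C@@H]1CCC(=O)OC(C)(C)C
F2 | step 10 | 2-thioxopyridin-1(2H)-yl ester of acid 14 | C=C1CC[C@@H]2[C@](C)(CC[C@@H](OC(C)=O)[C@]2(C)C(=O)OC)[C@H]1CCC(=O)ON1C=CC=CC1=S
F3 | step 10 | methyl (3R,4R,5R,9S,10R)-3-acetoxy-12-iodo-13,14,15,16-tetranorlabd-8(17)-en-19-oate | C=C1CC[C@@H]2[C@](C)(CC[C@@H](OC(C)=O)[C@]2(C)C(=O)OC)[C@H]1CCI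
F4 | step 10 | C12 alkylzinc iodide from F3 | C=C1CC[C@@H]2[C@](C)(CC[C@@H](OC(C)=O)[C@]2(C)C(=O)OC)[C@H]1CC[Zn]I
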